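## Analysis of the target

Compound 9 is 5,7-dihydroxy-6,8-dimethyl-2-pentacosyl-4H-chromen-4-one (C36H60O4). It is a benzo-γ-pyrone made of the benzene ring A (C4a, C5, C6, C7, C8, C8a) and the pyranone ring B (O1, C2, C3, C4, C4a, C8a), with an unbranched C25 chain on C2. It has no stereocentre and no configured double bond, so the whole problem is one of connectivity and substitution pattern. Ring A is hexasubstituted (OH on C5, CH3 on C6, OH on C7, CH3 on C8, O1 on C8a, the acyl carbon C4 on C4a) and keeps no C–H at which a mistake could be repaired later.

The plan is built on the unbroken carbon line C2–C3–C4–C4a–C8a–C8–C7–C6–C5, which carries oxygen on every second atom (C2, C4, C8a, C7, C5). The part O1/C2/C3/C4/C4a/C8a is a triacetic acid lactone unit, and the part C8–C7–C6–C5 with both C-methyl groups is a 2-methyl-3-oxopentanoate unit. The polarity alternates, so that C8 and C4a are donors and C8a and C5 are acceptors.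

The 2,4,6-trioxygenated 3,5-dimethylphenyl ketone inside 9 has a local mirror plane through C4a and C7. The oxygens on C5 and C8a are therefore equivalent, and ring B can close on either of them with the same result. Sensitive points are the electron-rich, easily oxidised and easily C-alkylated phloroglucinol ring, the reversible opening of ring B by alkoxide, and the vinylogously acidic CH2 of the chain next to C2.

The synthesis is hard for two reasons. Two C-methyl groups cannot be put on a phloroglucinol cleanly (over-alkylation, dearomatisation, O- against C-attack). The waxy chain also makes every intermediate poorly soluble in the cold and tedious to purify, which rewards a very short route without protecting groups.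

## Retrosynthetic reasoning

**9 to 6 and 7 (through 8).** Two bonds of ring A are cut, C8–C8a and C4a–C5.
- The cut leaves the C4a=C8a edge inside a monocyclic γ-pyrone, 6. It also leaves a four-carbon piece C5–C6–C7–C8 that already holds both methyl groups and O7 at the right oxidation level, the commercial β-keto ester 7.
- The cut follows the natural polarity. C8 is the γ-carbon of 7 (a donor as the dianion). C8a is the β-carbon of the enone of 6 and carries O1 plus one leaving group. C4a is the α-carbon of the same enone, and C5 is the ester carbonyl of 7.
- The gain is that all six substituents of ring A are placed by the ring construction itself. No C-methylation, no acylation of a phenol and no protecting group is needed.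
- The forward reaction has to join C8 to C8a with loss of the methoxy group (giving 8). It then has to close C4a onto C5 and aromatise.

**6 to 4.** Only the O–CH3 bond is cut. Compound 6 is the methyl ether of the minor tautomer of the hydroxy-α-pyrone 4. The ring of 4 is already ring B of 9 atom for atom (O1, C2, C3, C4, C4a, C8a). The methylation therefore does two things at once: it fixes the γ-pyrone form and it installs the leaving group on C8a. The forward reaction has to methylate the lactone carbonyl oxygen and not O4.

**4 to 3 and 2.** The bond between the first and the second carbon of the side chain is cut.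
- The first chain carbon is the methyl group of commercial triacetic acid lactone 3, which is acidified vinylogously by the ring.
- What remains is an even-numbered C24 electrophile, 2, from the natural fatty alcohol series.
- A cut directly at C2 would call for an odd-numbered C25 nucleophile, or for a C26 acyl unit plus a separate construction of the pyrone ring.

**2 to 1.** This is a functional group exchange of the primary alcohol 1 for bromide.

## Alternatives that were turned down

Alternative 1: the textbook route cuts O1–C2 and C2–C3, so that ring B is closed last on a finished ring A.
- Forward: 2,4-dimethylphloroglucinol A1 is C-acetylated to 3,5-dimethylphloracetophenone A2 and then O-acylated with hexacosanoyl chloride A3. A Baker–Venkataraman rearrangement gives 1-(2,4,6-trihydroxy-3,5-dimethylphenyl)octacosane-1,3-dione A4, and acid cyclodehydration gives 9.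
- Turned down: the real difficulty, the hexasubstituted ring A, is only moved into the preparation of A1. That preparation needs two rounds of one-carbon introduction and reduction on an ambident, air-sensitive triphenol.
- The three hydroxyl groups of A2 all compete for the costly A3, so an excess of it or protecting groups are needed.
- The count rises to seven to nine steps, while the key step builds only ring B, the easy ring.

Alternative 2: this route cuts C4a–C5 and O1–C2 in a fully open chain.
- Forward: the pentaketide ester methyl 2,4-dimethyl-3,5,7,9-tetraoxotetratriacontanoate A5 is folded by methoxide or Mg(OMe)2 (Claisen closure of ring A) and then by acid (ring B).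
- Turned down: A5 can only be assembled by acylating a polyanion with an ester that is more acidic than the conjugate acid of the nucleophile. Proton transfer therefore wins unless the carbonyl groups are masked and unmasked at the cost of steps.
- The free chain also has two productive wrong exits. One is lactonisation of the C8a enol onto C5 to an α-pyrone. The other is an aldol attack of C3 on C7 that can aromatise to a resorcinol.
- In the chosen route both exits are closed, because O1, C2, C3 and C8a are tied up in ring B from the start.

Alternative 3: ring A is made by a Danheiser benzannulation that forms C5–C6, C7–C8 and C4a–C5.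
- Forward: the diazo ketone 2-(2-diazopropanoyl)-6-pentacosyl-4H-pyran-4-one A6 undergoes a photochemical Wolff rearrangement to a pyranonyl(methyl)ketene.
- This ketene adds 1-(triisopropylsilyloxy)prop-1-yne A7. Four-electron opening and six-electron closure then give 5-hydroxy-6,8-dimethyl-2-pentacosyl-7-(triisopropylsilyloxy)-4H-chromen-4-one A8, which is desilylated.
- Turned down: A6 needs a 4-pyranone-2-carboxylic acid built in about five steps plus a diazo transfer.
- The light that triggers the Wolff step is also absorbed by the γ-pyrone, which has its own photochemical rearrangement path.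
- The six-electron closure must end on the electron-rich α-carbon of a vinylogous ester, and a deprotection follows. The way to the precursor costs more than the key step wins.

Key step: step 4

Assumption: the chain of the SMILES is read as unbranched pentacosyl (25 carbon atoms, 9 = C36H60O4). Since 9 has no stereocentre, no SMILES carries a stereodescriptor, and 8 is treated as a mixture of epimerisable diastereomers.

## Route

Step 1
Reactants: 1 1-tetracosanol
Product: 2 1-bromotetracosane
Conditions: 48% aq. HBr, conc. H2SO4, 110 °C (melt)
Reagents that add atoms: hydrogen bromide (HBr), SMILES Br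
Why: SN2 displacement of the protonated primary hydroxyl group by bromide (classical HBr/H2SO4 bromination), run above the melting point of 1; the hydroxyl group is the only functional group present.

Step 2
Reactants: 2 1-bromotetracosane; 3 4-hydroxy-6-methyl-2H-pyran-2-one (triacetic acid lactone)
Product: 4 4-hydroxy-6-pentacosyl-2H-pyran-2-one
Conditions: 3 (1.5 equiv), LiN(iPr)2 (3.2 equiv), THF/DMPU, −78 to 0 °C; 2 in THF, 0 °C to rt; aq. HCl
Reagents that add atoms: none
Why: Lateral alkylation of a dianion: the first equivalent of base gives the 4-oxido pyrone, the second removes a proton of the 6-methyl group, and the carbanion formed last is the site that is alkylated. The excess of dianion over 2 suppresses a second alkylation, and DMPU with a start at 0 °C keeps the waxy bromide in solution.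

Step 3
Reactants: 4 4-hydroxy-6-pentacosyl-2H-pyran-2-one
Product: 6 2-methoxy-6-pentacosyl-4H-pyran-4-one, via hydroxymethoxypyrylium triflate 5 (not isolated)
Conditions: MeOTf (1.2 equiv), CH2Cl2, rt; sat. aq. NaHCO3
Reagents that add atoms: methyl trifluoromethanesulfonate (MeOTf), SMILES COS(=O)(=O)C(F)(F)F
Why: A neutral protomeric ambident system is methylated by a hard methylating agent at the heteroatom that bears no proton, so the lactone carbonyl oxygen of 4 attacks MeOTf and gives 5, which loses the O4 proton in the basic wash; this is the standard entry to α-methoxy-γ-pyrones. No base is present during the alkylation, because the anion of 4 would give the 4-methoxy-2-pyrone isomer.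

Step 4
Reactants: 6 2-methoxy-6-pentacosyl-4H-pyran-4-one; 7 methyl 2-methyl-3-oxopentanoate
Product: 9 5,7-dihydroxy-6,8-dimethyl-2-pentacosyl-4H-chromen-4-one, via pyranone keto ester 8 (not isolated)
Conditions: 7 (3 equiv), LiN(iPr)2 (6.2 equiv), THF, 0 °C; 6 in THF, 0 °C to rt; MeOH, 60 °C; 2 M HCl
Reagents that add atoms: none
Why: Proposed new method: an anionic (4+2) benzannulation in which the dilithio dianion of 7 plays the part that an o-toluate carbanion plays in the Staunton–Weinreb annulation of methoxypyrones, the closest known reaction type. The γ-carbanion (future C8), the more basic and more nucleophilic site of a β-keto ester dianion, adds to C2 of 6, the β-carbon of the vinylogous ester and the only ring carbon with a leaving group, and loss of methoxide restores the pyranone and gives 8 (C8–C8a bond). Methoxide then removes the doubly activated C8–H of 8, and the extended enolate attacks the ester carbonyl through C4a in a 6-(enolexo)-exo-trig Claisen (Dieckmann-type) closure of ring A (C4a–C5 bond); loss of a second methoxide and two enolisations give the phloroglucinol ring and make the sequence irreversible. Site selectivity on 6 is needed and is secured by reversibility: addition of this stabilised carbanion at C4 or at the alkyl-bearing C6 can revert, and only addition at C2 is followed by expulsion of methoxide. Proton transfer from the chain CH2 next to the ring to the dianion is the main competitor; it destroys nothing and is answered by the excess of the cheap donor. The fold is channelled by the substrate: O1 is already tied up in ring B, so no α-pyrone lactone can form, and the methyl groups on C6 and C8 make every aldol mode end at a quaternary carbon that cannot aromatise. No stereocentre is created in 9, and the two in 8 are erased. Should methoxide open ring B, the acid quench closes it again on either of the two equivalent ortho hydroxyl groups and gives the same 9.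

## Compound list

1 | 1-tetracosanol | CCCCCCCCCCCCCCCCCCCCCCCCO | starting material
2 | 1-bromotetracosane | CCCCCCCCCCCCCCCCCCCCCCCCBr | intermediate
3 | 4-hydroxy-6-methyl-2H-pyran-2-one (triacetic acid lactone) | Cc1cc(O)cc(=O)o1 | starting material
4 | 4-hydroxy-6-pentacosyl-2H-pyran-2-one | CCCCCCCCCCCCCCCCCCCCCCCCCc1cc(O)cc(=O)o1 | intermediate
5 | 4-hydroxy-2-methoxy-6-pentacosylpyrylium trifluoromethanesulfonate | CCCCCCCCCCCCCCCCCCCCCCCCCc1cc(O)cc(OC)[o+]1.[O-]S(=O)(=O)C(F)(F)F | intermediate
6 | 2-methoxy-6-pentacosyl-4H-pyran-4-one | CCCCCCCCCCCCCCCCCCCCCCCCCc1cc(=O)cc(OC)o1 | intermediate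
7 | methyl 2-methyl-3-oxopentanoate | CCC(=O)C(C)C(=O)OC | starting material
8 | methyl 2-methyl-3-oxo-4-(4-oxo-6-pentacosyl-4H-pyran-2-yl)pentanoate (mixture of diastereomers) | CCCCCCCCCCCCCCCCCCCCCCCCCc1cc(=O)cc(o1)C(C)C(=O)C(C)C(=O)OC | intermediate
9 | 5,7-dihydroxy-6,8-dimethyl-2-pentacosyl-4H-chromen-4-one | CCCCCCCCCCCCCCCCCCCCCCCCCc1cc(=O)c2c(O)c(C)c(O)c(C)c2o1 | target

## Step count and least certain steps

Total step count: 4.
Longest linear sequence: 4 steps (1, 2, 4, 6, 9).

**Step 4 (key step, bears the label).**
- Most likely failures in the coupling: proton transfer from the chain CH2 of 6 to the dianion may outrun the addition. Alternatively, the addition may go to the alkyl-bearing ring carbon, followed by opening of ring B.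
- Most likely failures in the closure: it may stall at the stage of 8, because the ester is deactivated as part of a β-keto ester enolate. Methoxide may also cleave the ketone by a retro-Claisen reaction.
- The fallback uses known chemistry. It inverts the mode of activation and makes the two bonds in separate steps, with no strong base in the coupling.
- From 7, Me3SiCl and Et3N give methyl 2-methyl-3-(trimethylsilyloxy)pent-2-enoate F1. LiN(iPr)2 followed by Me3SiCl then gives the 1,3-bis(silyloxy)diene 1-methoxy-2-methyl-1,3-bis(trimethylsilyloxy)penta-1,3-diene F2.
- Compound 6 is converted with Me3SiOTf in CH2Cl2 (−78 to 0 °C) into 2-methoxy-6-pentacosyl-4-(trimethylsilyloxy)pyrylium triflate F3. F2 attacks F3 through its terminal carbon, a vinylogous Mukaiyama–Michael addition of the kind known for silyl-triflate-activated 4-pyranones and chromones.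
- Loss of the methoxy group and aqueous work-up give 8, which is now isolated.
- Compound 8 is closed with the non-nucleophilic base DBU in toluene at 80 °C. This is the Claisen cyclisation known from 3,5,7-triketo esters to acylphloroglucinols, and the route is rejoined at 9.

**Step 2.**
- Most likely failure: the dilithio salt of 3 is sparingly soluble and sluggish, and the bromide separates from cold THF. C-alkylation then becomes slow, and O-alkylation at O4 or a second alkylation gains ground.
- The fallback alkylates an open chain and closes the ring afterwards.
- From 3, Mg(OMe)2 in MeOH at reflux opens the lactone to methyl 3,5-dioxohexanoate F4.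
- The trianion of F4 (LiN(iPr)2, 3.1 equiv, THF, 0 °C) is more soluble and more nucleophilic at its terminal carbon. It is alkylated by 2 to methyl 3,5-dioxotriacontanoate F5.
- DBU in toluene lactonises F5, and the route is rejoined at 4.

**Step 3.**
- Most likely failure: competing methylation at O4 through the minor tautomer or through traces of base, and over-methylation to a dimethoxypyrylium salt. Two waxy isomers would then have to be separated.
- The fallback changes the leaving group to one whose installation cannot be ambiguous.
- From 2, alkylation of the dianion of acetylacetone (LiN(iPr)2, 2 equiv, THF) gives nonacosane-2,4-dione F6.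
- Deprotonation of F6 (LiN(iPr)2, 3 equiv), CS2 and then MeI (2 equiv) give the ketene dithioacetal 1,1-bis(methylsulfanyl)triacont-1-ene-3,5-dione F7.
- Warming F7 with catalytic TsOH in toluene closes the ring through the enol oxygen to 2-(methylsulfanyl)-6-pentacosyl-4H-pyran-4-one F8.
- F8 takes the place of 6 under the conditions of step 4, with methanethiolate as the leaving group, and the route is rejoined at 9.

## Further compounds

F1 | step 4 | methyl 2-methyl-3-(trimethylsilyloxy)pent-2-enoate (mixture of double bond isomers) | CCC(O[Si](C)(C)C)=C(C)C(=O)OC
F2 | step 4 | 1-methoxy-2-methyl-1,3-bis(trimethylsilyloxy)penta-1,3-diene (mixture of double bond isomers) | CC=C(O[Si](C)(C)C)C(C)=C(OC)O[Si](C)(C)C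
F3 | step 4 | 2-methoxy-6-pentacosyl-4-(trimethylsilyloxy)pyrylium trifluoromethanesulfonate | CCCCCCCCCCCCCCCCCCCCCCCCCc1cc(O[Si](C)(C)C)cc(OC)[o+]1.[O-]S(=O)(=O)C(F)(F)F
F4 | step 2 | methyl 3,5-dioxohexanoate | CC(=O)CC(=O)CC(=O)OC
F5 | step 2 | methyl 3,5-dioxotriacontanoate | CCCCCCCCCCCCCCCCCCCCCCCCCC(=O)CC(=O)CC(=O)OC
F6 | step 3 | nonacosane-2,4-dione | CCCCCCCCCCCCCCCCCCCCCCCCCC(=O)CC(C)=O
F7 | step 3 | 1,1-bis(methylsulfanyl)triacont-1-ene-3,5-dione | CCCCCCCCCCCCCCCCCCCCCCCCCC(=O)CC(=O)C=C(SC)SC
F8 | step 3 | 2-(methylsulfanyl)-6-pentacosyl-4H-pyran-4-one | CCCCCCCCCCCCCCCCCCCCCCCCCc1cc(=O)cc(SC)o1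
A1 | alternative 1 | 2,4-dimethylphloroglucinol (2,4-dimethylbenzene-1,3,5-triol) | Cc1c(O)cc(O)c(C)c1O
A2 | alternative 1 | 3,5-dimethylphloracetophenone (1-(2,4,6-trihydroxy-3,5-dimethylphenyl)ethanone) | CC(=O)c1c(O)c(C)c(O)c(C)c1O
A3 | alternative 1 | hexacosanoyl chloride | CCCCCCCCCCCCCCCCCCCCCCCCCC(=O)Cl
A4 | alternative 1 | 1-(2,4,6-trihydroxy-3,5-dimethylphenyl)octacosane-1,3-dione | CCCCCCCCCCCCCCCCCCCCCCCCCC(=O)CC(=O)c1c(O)c(C)c(O)c(C)c1O
A5 | alternative 2 | methyl 2,4-dimethyl-3,5,7,9-tetraoxotetratriacontanoate | CCCCCCCCCCCCCCCCCCCCCCCCCC(=O)CC(=O)CC(=O)C(C)C(=O)C(C)C(=O)OC
A6 | alternative 3 | 2-(2-diazopropanoyl)-6-pentacosyl-4H-pyran-4-one | CCCCCCCCCCCCCCCCCCCCCCCCCc1cc(=O)cc(o1)C(=O)C(C)=[N+]=[N-]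
A7 | alternative 3 | 1-(triisopropylsilyloxy)prop-1-yne | CC#CO[Si](C(C)C)(C(C)C)C(C)C
A8 | alternative 3 | 5-hydroxy-6,8-dimethyl-2-pentacosyl-7-(triisopropylsilyloxy)-4H-chromen-4-one | CCCCCCCCCCCCCCCCCCCCCCCCCc1cc(=O)c2c(O)c(C)c(O[Si](C(C)C)(C(C)C)C(C)C)c(C)c2o1
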